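**Plan**

- Retrosynthesis first cuts the two C–C bonds of the CH2 bridge (formaldehyde coupling). This gives ring A as butanoylphloroglucinol 18 and ring B as propanoylfilicinic acid 15.
- Ring B is then cut at the bond between its C(CH3)2 carbon and the ring carbonyl carbon next to the acyl-bearing carbon (6π-closure of a dienylketene). The dienylketene goes back through a cyclobutenone to ynol ether 5 and cyclobutenone 8, and 8 to dimethylketene plus ethoxyacetylene.
- Feature used: ring B is a cyclohexadienone whose sp3 carbon carries two methyl groups between two carbonyl-level carbons. It cannot become a phenol, and its C(=O)–C(CH3)2 bond is the bond a dienylketene closes. Its 1,3,5-oxygen pattern maps onto one ketene and two ynol ether units.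
- Forward: four-membered ring 8 first, then ring B in one strain-releasing cascade, then side-chain oxidation (carbinol helper to ketone) and enol ether hydrolysis, then ring A is joined through CH2.
- Stereochemistry: the target has no stereocentre. The one centre made on the way (silyloxy carbinol) is racemic and is erased by oxidation in step 6.

Key step: step 4

Remark: the target is drawn as one enol tautomer of a cyclic β-triketone; tautomers are treated as one compound, and every chiral intermediate is racemic.

**Step 1**
Reactants: 1 ethoxyacetylene, 2 propanal
Product: 4 rac-1-ethoxypent-1-yn-3-ol, via lithium ethoxyacetylide 3 (not isolated)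
Conditions: n-BuLi, THF, −78 °C; then 2, −78 → 0 °C; H2O quench
Reagents that add atoms: none
Why: Deprotonation of the terminal ynol ether and 1,2-addition of the acetylide to the aldehyde (acetylide addition to a carbonyl group) should give the propargylic alcohol; the new stereocentre is uncontrolled and is removed in step 6.

**Step 2**
Reactants: 4 rac-1-ethoxypent-1-yn-3-ol
Product: 5 rac-tert-butyl[(1-ethoxypent-1-yn-3-yl)oxy]dimethylsilane
Conditions: TBSCl, imidazole, DMF, 0 °C → rt
Reagents that add atoms: tert-butyldimethylsilyl chloride (TBSCl), CC(C)(C)[Si](C)(C)Cl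
Why: Silyl ether formation at a secondary alcohol masks the hydroxyl group, which would otherwise trap the ketenes of step 4, under conditions that leave the acid-sensitive ynol ether intact.

**Step 3**
Reactants: 6 isobutyryl chloride, 1 ethoxyacetylene
Product: 8 3-ethoxy-4,4-dimethylcyclobut-2-en-1-one, via dimethylketene 7 (not isolated)
Conditions: 1 (1.5 equiv), Et3N, MeCN, 0 → 40 °C
Reagents that add atoms: none
Why: Dehydrochlorination gives dimethylketene, which should undergo the regioselective thermal [2+2] cycloaddition of a ketene to an ynol ether (alkyne CH to the ketene carbonyl carbon), a standard entry to 3-alkoxycyclobutenones.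

**Step 4**
Reactants: 8 3-ethoxy-4,4-dimethylcyclobut-2-en-1-one, 5 rac-tert-butyl[(1-ethoxypent-1-yn-3-yl)oxy]dimethylsilane
Product: 12 rac-2-[1-(tert-butyldimethylsilyloxy)propyl]-3,5-diethoxy-6,6-dimethylcyclohexa-2,4-dien-1-one, via vinylketene 9 (not isolated), via alkenylcyclobutenone 10 (not isolated), via dienylketene 11 (not isolated)
Conditions: 8 (1.5 equiv), toluene, sealed tube, 80 °C, then 110 °C
Reagents that add atoms: none
Why: Proposed new method: heating should open 8 by 4π-electrocyclic cleavage to vinylketene 9, the polarized ynol ether 5 should add to the ketene C=C bond in a regioselective [2+2] cycloaddition to give 10, release of four-ring strain in a second 4π-opening should give dienylketene 11, and thermal disrotatory 6π-electrocyclization should join the ketene carbon to the C(CH3)2 terminus to give the 6,6-dimethylcyclohexa-2,4-dienone. The closest known reaction type is the Danheiser benzannulation of cyclobutenones with alkoxy- or siloxyalkynes, together with the known thermal reclosure of dienylketenes to cyclohexa-2,4-dienones; new is the use of a 3-alkoxy-4,4-dialkylcyclobutenone, whose quaternary carbon stops the cascade at the dienone instead of a phenol. Two rings are closed, the transient four-membered ring by [2+2] cycloaddition and the six-membered ring by 6π-electrocyclization; no stereocentre is created, because the new sp3 carbon carries two methyl groups, and the silyloxy carbinol centre is carried through racemic. The step needs the right orientation of the [2+2] addition, secured by the ethoxy group, which makes the alkyne carbon bearing the side chain the nucleophile that bonds to the ketene carbonyl carbon, so the future acyl carbon ends next to the new bond. It also needs ketene and isobutenyl arm cis in 11, secured because the opening of 10 is reversible and only the cis isomer is drained by closure. The silyl ether keeps the hydroxyl group from trapping the ketenes, and the temperature is held at 80 °C until 5 is consumed so that thermal loss of ethylene from the ynol ether does not compete.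

**Step 5**
Reactants: 12 rac-2-[1-(tert-butyldimethylsilyloxy)propyl]-3,5-diethoxy-6,6-dimethylcyclohexa-2,4-dien-1-one
Product: 13 rac-3,5-diethoxy-2-(1-hydroxypropyl)-6,6-dimethylcyclohexa-2,4-dien-1-one
Conditions: TBAF, AcOH, THF, 0 °C → rt
Reagents that add atoms: none
Why: Fluoride-mediated silyl ether cleavage, buffered by acetic acid, should free the carbinol while the two ethyl enol ethers, inert to fluoride, stay in place.

**Step 6**
Reactants: 13 rac-3,5-diethoxy-2-(1-hydroxypropyl)-6,6-dimethylcyclohexa-2,4-dien-1-one
Product: 14 3,5-diethoxy-6,6-dimethyl-2-propanoylcyclohexa-2,4-dien-1-one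
Conditions: Dess–Martin periodinane, pyridine, CH2Cl2, 0 °C → rt
Reagents that add atoms: none
Why: Dess–Martin oxidation of the secondary allylic alcohol under pyridine buffering should give the ketone without exposing the acid-labile enol ethers to acid, and it removes the only stereocentre of the route.

**Step 7**
Reactants: 14 3,5-diethoxy-6,6-dimethyl-2-propanoylcyclohexa-2,4-dien-1-one
Product: 15 3,5-dihydroxy-4,4-dimethyl-2-propanoylcyclohexa-2,5-dien-1-one (propanoylfilicinic acid)
Conditions: 2 M aq. HCl, THF, rt → 50 °C
Reagents that add atoms: water, O
Why: Acid-catalysed hydrolysis of the two vinylogous ester (enol ether) groups by conjugate addition of water and loss of ethanol should give the free triketone, which is stable as its chelated enol.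

**Step 8**
Reactants: 16 phloroglucinol, 17 butyryl chloride
Product: 18 1-(2,4,6-trihydroxyphenyl)butan-1-one
Conditions: AlCl3, PhNO2/CH2Cl2, 0 → 50 °C; then ice, aq. HCl
Reagents that add atoms: none
Why: Friedel–Crafts acylation of phloroglucinol is the standard route to phloroacylophenones, and mono-acylation is favoured because the first acyl group deactivates the ring.

**Step 9**
Reactants: 15 propanoylfilicinic acid, 18 1-(2,4,6-trihydroxyphenyl)butan-1-one, 19 formaldehyde
Product: 21 3,5-dihydroxy-4,4-dimethyl-2-propanoyl-6-[(3-butanoyl-2,4,6-trihydroxyphenyl)methyl]cyclohexa-2,5-dien-1-one (the target), via methylidene trione 20 (not isolated)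
Conditions: 18 (3 equiv), 37% aq. 19 (1 equiv), 1% aq. NaOH, 0 °C → rt; then 2 M HCl
Reagents that add atoms: none
Why: Knoevenagel condensation of formaldehyde at the only free ring carbon of 15 gives 20, which should be trapped by Michael-type addition of a free ring position of 18, the classical formaldehyde coupling of acylfilicinic acids with acylphloroglucinols; excess 18 limits double alkylation and homodimer formation.

**Compound list**

1 | ethoxyacetylene (ethoxyethyne) | C#COCC | starting material
2 | propanal | CCC=O | starting material
3 | lithium ethoxyacetylide | [Li]C#COCC | intermediate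
4 | rac-1-ethoxypent-1-yn-3-ol | CCC(O)C#COCC | intermediate
5 | rac-tert-butyl[(1-ethoxypent-1-yn-3-yl)oxy]dimethylsilane | CCC(O[Si](C)(C)C(C)(C)C)C#COCC | intermediate
6 | isobutyryl chloride (2-methylpropanoyl chloride) | CC(C)C(Cl)=O | starting material
7 | dimethylketene | CC(C)=C=O | intermediate
8 | 3-ethoxy-4,4-dimethylcyclobut-2-en-1-one | CCOC1=CC(=O)C1(C)C | intermediate
9 | 3-ethoxy-4-methylpenta-1,3-dien-1-one (vinylketene) | O=C=CC(OCC)=C(C)C | intermediate
10 | 2-[1-(tert-butyldimethylsilyloxy)propyl]-3-ethoxy-4-(1-ethoxy-2-methylprop-1-en-1-yl)cyclobut-2-en-1-one (racemic, mixture of diastereomers) | CCC(O[Si](C)(C)C(C)(C)C)C1=C(OCC)C(C(OCC)=C(C)C)C1=O | intermediate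
11 | (3E)-2-[1-(tert-butyldimethylsilyloxy)propyl]-3,5-diethoxy-6-methylhepta-1,3,5-trien-1-one (dienylketene, racemic) | O=C=C(C(CC)O[Si](C)(C)C(C)(C)C)/C(OCC)=C\C(OCC)=C(C)C | intermediate
12 | rac-2-[1-(tert-butyldimethylsilyloxy)propyl]-3,5-diethoxy-6,6-dimethylcyclohexa-2,4-dien-1-one | CCC(O[Si](C)(C)C(C)(C)C)C1=C(OCC)C=C(OCC)C(C)(C)C1=O | intermediate
13 | rac-3,5-diethoxy-2-(1-hydroxypropyl)-6,6-dimethylcyclohexa-2,4-dien-1-one | CCC(O)C1=C(OCC)C=C(OCC)C(C)(C)C1=O | intermediate
14 | 3,5-diethoxy-6,6-dimethyl-2-propanoylcyclohexa-2,4-dien-1-one | CCC(=O)C1=C(OCC)C=C(OCC)C(C)(C)C1=O | intermediate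
15 | 3,5-dihydroxy-4,4-dimethyl-2-propanoylcyclohexa-2,5-dien-1-one (propanoylfilicinic acid) | CCC(=O)C1=C(O)C(C)(C)C(O)=CC1=O | intermediate
16 | phloroglucinol (benzene-1,3,5-triol) | Oc1cc(O)cc(O)c1 | starting material
17 | butyryl chloride | CCCC(Cl)=O | starting material
18 | 1-(2,4,6-trihydroxyphenyl)butan-1-one | CCCC(=O)c1c(O)cc(O)cc1O | intermediate
19 | formaldehyde | C=O | starting material
20 | 5-hydroxy-6,6-dimethyl-2-methylidene-4-propanoylcyclohex-4-ene-1,3-dione (methylidene trione) | C=C1C(=O)C(C(=O)CC)=C(O)C(C)(C)C1=O | intermediate
21 | 3,5-dihydroxy-4,4-dimethyl-2-propanoyl-6-[(3-butanoyl-2,4,6-trihydroxyphenyl)methyl]cyclohexa-2,5-dien-1-one | CCCC(=O)c1c(O)cc(O)c(CC2=C(O)C(C)(C)C(O)=C(C(=O)CC)C2=O)c1O | target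

**Step count and risks**

Total step count: 9. Longest linear sequence: 7 steps (steps 1, 2, 4, 5, 6, 7, 9).

Steps most likely to fail:

1. Step 4 (proposed new method). The electrocyclic opening of the vinylogous ester 8 may be too slow at temperatures at which ynol ether 5 survives (thermal loss of ethylene). Vinylketene 9 may also be diverted by a [1,5]-hydrogen shift from a methyl group or by self-condensation before it meets 5. The fallback uses known chemistry and no annulation, and sets out from 16. Friedel–Crafts acylation of 16 with propanoyl chloride and AlCl3 should give 1-(2,4,6-trihydroxyphenyl)propan-1-one F1. Dearomatizing geminal C-methylation of this compound with MeI and NaOMe in MeOH, the classical entry to acylfilicinic acids, should give 15 after separation from under- and over-methylated material. The route is rejoined at 15.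

2. Step 6. Ionization of the hydroxyl group of 13 (the cation is stabilized through the ring by both ethoxy groups) may cause elimination or substitution before or during oxidation, and the electron-rich dienol ether may be attacked by the oxidant. The fallback gives up the side-chain handle and adds the acyl group after ring formation; it sets out from 8 and presupposes that the annulation type of step 4 works. The annulation is run with ethoxyacetylene 1 itself and should proceed via 9, via 3-ethoxy-4-(1-ethoxy-2-methylprop-1-en-1-yl)cyclobut-2-en-1-one F2 and via (3E)-3,5-diethoxy-6-methylhepta-1,3,5-trien-1-one F3, none of them isolated, to 3,5-diethoxy-6,6-dimethylcyclohexa-2,4-dien-1-one F4. Hydrolysis with aqueous HCl should give filicinic acid F5. Friedel–Crafts C-acylation of this triketone with propanoyl chloride and AlCl3 in nitrobenzene should give 15, where the route is rejoined.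

3. Step 9. The one-pot coupling is statistical: 20 may be captured by a second molecule of 15, 18 may be alkylated at both free positions, and 18 may couple with itself. The fallback is a stepwise Mannich route that sets out from 15. Aminomethylation with dimethylmethylideneammonium iodide in MeCN should give 6-[(dimethylamino)methyl]-3,5-dihydroxy-4,4-dimethyl-2-propanoylcyclohexa-2,5-dien-1-one F6, which is isolated and then heated with an excess of 18 in dioxane. Loss of dimethylamine regenerates 20 only in the presence of 18 and should give 21 directly, where the route is rejoined.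

**Further compounds**

F1 | step 4 | 1-(2,4,6-trihydroxyphenyl)propan-1-one | CCC(=O)c1c(O)cc(O)cc1O
F2 | step 6 | 3-ethoxy-4-(1-ethoxy-2-methylprop-1-en-1-yl)cyclobut-2-en-1-one (racemic, not isolated) | O=C1C=C(OCC)C1C(OCC)=C(C)C
F3 | step 6 | (3E)-3,5-diethoxy-6-methylhepta-1,3,5-trien-1-one (not isolated) | O=C=C/C(OCC)=C\C(OCC)=C(C)C
F4 | step 6 | 3,5-diethoxy-6,6-dimethylcyclohexa-2,4-dien-1-one | O=C1C=C(OCC)C=C(OCC)C1(C)C
F5 | step 6 | filicinic acid (3,5-dihydroxy-4,4-dimethylcyclohexa-2,5-dien-1-one) | O=C1C=C(O)C(C)(C)C(O)=C1
F6 | step 9 | 6-[(dimethylamino)methyl]-3,5-dihydroxy-4,4-dimethyl-2-propanoylcyclohexa-2,5-dien-1-one | CN(C)CC1=C(O)C(C)(C)C(O)=C(C(=O)CC)C1=O
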